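**Retrosynthetic overview**
1. The oxolane (ring B) is formed last by 5-exo bromoetherification of a hydroxy oxocene: the C6 hydroxyl adds to C9 and bromine to C10 of the ring Z-alkene.
2. The terminal enyne comes from a Sonogashira coupling on an (E)-iodoalkene; the oxocene (ring A) is formed first, by ring-closing metathesis of an acyclic diene ether.
3. The diene ether comes from allylation of an α-acetoxy ether made by reductive acetylation of an ester; this sets C7.
4. The ester is made by late esterification of fragment 1, (2R,4E)-2-silyloxy-5-iodopent-4-enoic acid (from (S)-glycidol and acetylide), with fragment 2, (3R,4S)-4-bromohept-6-en-3-ol (from (R)-2-aminobutanoic acid and allylsilane).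
5. Ring order: ring A (eight-membered) by metathesis, then ring B (five-membered) by bromoetherification.

Assumption: atoms are numbered C1 (alkyne CH) to C15 (ethyl CH3) along the target chain in all intermediates, and compounds 1, 3, 11, 18 and 27 are bought.

**Fragment 1 (steps 1–7)**

Step 1
Reactants: 1 (S)-oxiran-2-ylmethanol ((S)-glycidol)
Product: 2 (R)-2-{[(4-methoxybenzyl)oxy]methyl}oxirane
Conditions: NaH, PMBCl, Bu4NI (cat.), THF/DMF, 0 °C → rt
Reagents that add atoms: 4-methoxybenzyl chloride, COc1ccc(CCl)cc1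
Why: Williamson etherification of the primary alkoxide leaves the epoxide carbon untouched (the Payne rearrangement of glycidol is degenerate); the descriptor changes from S to R only because the CIP priorities change.

Step 2
Reactants: 2 (R)-2-{[(4-methoxybenzyl)oxy]methyl}oxirane; 3 lithium acetylide–ethylenediamine complex (LiC≡CH·H2NCH2CH2NH2)
Product: 4 (R)-1-[(4-methoxybenzyl)oxy]pent-4-yn-2-ol
Conditions: DMSO, 0 °C → rt; then H2O
Reagents that add atoms: none
Why: SN2 epoxide opening by the acetylide at the unsubstituted carbon gives the homopropargylic alcohol without touching the C6 stereocentre.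

Step 3
Reactants: 4 (R)-1-[(4-methoxybenzyl)oxy]pent-4-yn-2-ol
Product: 5 (R)-tert-butyl({1-[(4-methoxybenzyl)oxy]pent-4-yn-2-yl}oxy)dimethylsilane
Conditions: TBSCl, imidazole, DMF, rt
Reagents that add atoms: tert-butyldimethylsilyl chloride, CC(C)(C)[Si](C)(C)Cl
Why: Standard silylation gives a bulky, non-chelating C6 ether that later steers the C7 allylation and is removed by fluoride.

Step 4
Reactants: 5 (R)-tert-butyl({1-[(4-methoxybenzyl)oxy]pent-4-yn-2-yl}oxy)dimethylsilane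
Product: 7 tert-butyl({(2R,4E)-5-iodo-1-[(4-methoxybenzyl)oxy]pent-4-en-2-yl}oxy)dimethylsilane, via alkenylzirconocene chloride 6 (not isolated)
Conditions: Cp2Zr(H)Cl, THF, rt, dark; then I2, 0 °C
Reagents that add atoms: iodine, II
Why: Schwartz hydrozirconation adds Zr–H syn with zirconium at the terminal carbon, and iodinolysis with retention gives only the (E)-iodoalkene.

Step 5
Reactants: 7 tert-butyl({(2R,4E)-5-iodo-1-[(4-methoxybenzyl)oxy]pent-4-en-2-yl}oxy)dimethylsilane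
Product: 8 (2R,4E)-2-[(tert-butyldimethylsilyl)oxy]-5-iodopent-4-en-1-ol
Conditions: DDQ, CH2Cl2/pH 7 phosphate buffer, 0 °C → rt
Reagents that add atoms: none
Why: Oxidative PMB-ether cleavage under neutral conditions leaves the silyl ether and the iodoalkene intact and avoids silyl migration.

Step 6
Reactants: 8 (2R,4E)-2-[(tert-butyldimethylsilyl)oxy]-5-iodopent-4-en-1-ol
Product: 9 (2R,4E)-2-[(tert-butyldimethylsilyl)oxy]-5-iodopent-4-enal
Conditions: Dess–Martin periodinane, CH2Cl2, 0 °C → rt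
Reagents that add atoms: none
Why: Dess–Martin oxidation gives the α-silyloxy aldehyde without base, so C6 is not epimerised.

Step 7
Reactants: 9 (2R,4E)-2-[(tert-butyldimethylsilyl)oxy]-5-iodopent-4-enal
Product: 10 (2R,4E)-2-[(tert-butyldimethylsilyl)oxy]-5-iodopent-4-enoic acid
Conditions: NaClO2, NaH2PO4, 2-methylbut-2-ene, tBuOH/H2O, rt
Reagents that add atoms: sodium chlorite, [Na+].[O-]Cl=O
Why: Pinnick oxidation is mild enough for the α-silyloxy centre, and the alkene scavenger keeps HOCl away from the iodoalkene.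

**Fragment 2 (steps 8–14)**

Step 8
Reactants: 11 (R)-2-aminobutanoic acid
Product: 14 (R)-2-hydroxybutanoic acid, via diazonium carboxylate 12 (not isolated), via alpha-lactone 13 (not isolated)
Conditions: NaNO2, 1 M H2SO4 (aq), 0 °C → rt
Reagents that add atoms: water, O
Why: Diazotisation of the α-amino acid proceeds with net retention (double inversion through the α-lactone), which fixes C13 as R.

Step 9
Reactants: 14 (R)-2-hydroxybutanoic acid
Product: 15 methyl (R)-2-hydroxybutanoate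
Conditions: MeOH, H2SO4 (cat.), reflux
Reagents that add atoms: methanol, CO
Why: Fischer esterification does not involve the stereocentre.

Step 10
Reactants: 15 methyl (R)-2-hydroxybutanoate
Product: 16 methyl (R)-2-(benzyloxy)butanoate
Conditions: BnOC(=NH)CCl3, TfOH (cat.), cyclohexane/CH2Cl2, rt
Reagents that add atoms: benzyl 2,2,2-trichloroacetimidate, N=C(OCc1ccccc1)C(Cl)(Cl)Cl
Why: Acid-catalysed trichloroacetimidate benzylation needs no base, so the α-stereocentre is not racemised, and the benzyl ether can chelate in step 12.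

Step 11
Reactants: 16 methyl (R)-2-(benzyloxy)butanoate
Product: 17 (R)-2-(benzyloxy)butanal
Conditions: iBu2AlH, CH2Cl2, −78 °C; MeOH, then aq. potassium sodium tartrate
Reagents that add atoms: none
Why: Partial ester reduction stops at the chelated tetrahedral aluminium intermediate at −78 °C; the aldehyde is used crude to avoid epimerisation.

Step 12
Reactants: 17 (R)-2-(benzyloxy)butanal; 18 allyltrimethylsilane
Product: 19 (3R,4R)-3-(benzyloxy)hept-6-en-4-ol
Conditions: SnCl4, CH2Cl2, −78 °C; then 18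
Reagents that add atoms: none
Why: Chelation-controlled Hosomi–Sakurai allylation: the allylsilane attacks the five-membered Sn chelate anti to the ethyl group (Cram chelate model) and gives the 12,13-syn alcohol (12R).

Step 13
Reactants: 19 (3R,4R)-3-(benzyloxy)hept-6-en-4-ol
Product: 20 ({[(3R,4S)-4-bromohept-6-en-3-yl]oxy}methyl)benzene
Conditions: CBr4, P(n-Oct)3, toluene, 70 °C
Reagents that add atoms: carbon tetrabromide, BrC(Br)(Br)Br
Why: Appel bromination displaces the alkoxyphosphonium by SN2 with inversion and sets C12 as S.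

Step 14
Reactants: 20 ({[(3R,4S)-4-bromohept-6-en-3-yl]oxy}methyl)benzene
Product: 21 (3R,4S)-4-bromohept-6-en-3-ol
Conditions: BCl3, CH2Cl2, −78 → −20 °C; aq. NaHCO3
Reagents that add atoms: none
Why: Lewis-acid debenzylation cleaves the benzylic C–O bond only, so the alkene, the secondary bromide and both stereocentres survive.

**Fragment union and end game (steps 15–21)**

Step 15
Reactants: 10 (2R,4E)-2-[(tert-butyldimethylsilyl)oxy]-5-iodopent-4-enoic acid; 21 (3R,4S)-4-bromohept-6-en-3-ol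
Product: 22 (3R,4S)-4-bromohept-6-en-3-yl (2R,4E)-2-[(tert-butyldimethylsilyl)oxy]-5-iodopent-4-enoate
Conditions: DCC, DMAP (cat.), CH2Cl2, 0 °C → rt
Reagents that add atoms: none
Why: Steglich esterification joins the two fragments under nearly neutral conditions, so the bromohydrin is not closed to an epoxide and C6 is not epimerised.

Step 16
Reactants: 22 (3R,4S)-4-bromohept-6-en-3-yl (2R,4E)-2-[(tert-butyldimethylsilyl)oxy]-5-iodopent-4-enoate
Product: 24 (2R,4E)-1-{[(3R,4S)-4-bromohept-6-en-3-yl]oxy}-2-[(tert-butyldimethylsilyl)oxy]-5-iodopent-4-en-1-yl acetate, via aluminium hemiacetal 23 (not isolated)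
Conditions: iBu2AlH, CH2Cl2, −78 °C; then pyridine, DMAP, Ac2O, −78 °C → rt
Reagents that add atoms: acetic anhydride, CC(=O)OC(C)=O
Why: Rychnovsky reductive acetylation traps the α-oxygenated aluminium hemiacetal as the α-acetoxy ether, turning the ester into the C7–O–C13 ether; the acetal epimers do not matter.

Step 17
Reactants: 24 (2R,4E)-1-{[(3R,4S)-4-bromohept-6-en-3-yl]oxy}-2-[(tert-butyldimethylsilyl)oxy]-5-iodopent-4-en-1-yl acetate; 18 allyltrimethylsilane
Product: 25 tert-butyl{[(1E,4R,5S)-5-{[(3R,4S)-4-bromohept-6-en-3-yl]oxy}-1-iodoocta-1,7-dien-4-yl]oxy}dimethylsilane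
Conditions: 18 (4 equiv), BF3·OEt2, CH2Cl2, −78 °C
Reagents that add atoms: none
Why: Hosomi–Sakurai allylation of the (E)-oxocarbenium ion formed from both acetal epimers; under non-chelating conditions the bulky C6 silyloxy group directs polar Felkin–Anh (Cornforth) attack and the 6,7-anti ether (7S) is expected as the major isomer.

Step 18
Reactants: 25 tert-butyl{[(1E,4R,5S)-5-{[(3R,4S)-4-bromohept-6-en-3-yl]oxy}-1-iodoocta-1,7-dien-4-yl]oxy}dimethylsilane
Product: 26 tert-butyl{[(1R,3E)-1-[(2S,4Z,7S,8R)-7-bromo-8-ethyl-3,6,7,8-tetrahydro-2H-oxocin-2-yl]-4-iodobut-3-en-1-yl]oxy}dimethylsilane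
Conditions: second-generation Grubbs catalyst RuCl2(=CHPh)(H2IMes)(PCy3) (10 mol %), CH2Cl2 (2 mM), 40 °C
Reagents that add atoms: none
Why: Ring-closing metathesis of the two terminal alkenes forms ring A, helped by the gauche C6–O/C7–O and C12–Br/C13–O arrangements; the eight-membered ring enforces the Z alkene and the 1-iodoalkene is a poor metathesis partner.

Step 19
Reactants: 26 tert-butyl{[(1R,3E)-1-[(2S,4Z,7S,8R)-7-bromo-8-ethyl-3,6,7,8-tetrahydro-2H-oxocin-2-yl]-4-iodobut-3-en-1-yl]oxy}dimethylsilane; 27 ethynyltrimethylsilane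
Product: 28 tert-butyl{[(1R,3E)-1-[(2S,4Z,7S,8R)-7-bromo-8-ethyl-3,6,7,8-tetrahydro-2H-oxocin-2-yl]-6-(trimethylsilyl)hex-3-en-5-yn-1-yl]oxy}dimethylsilane
Conditions: Pd(PPh3)4 (5 mol %), CuI (10 mol %), iPr2NH, THF, rt
Reagents that add atoms: none
Why: Sonogashira coupling of the alkenyl iodide proceeds with retention of the E geometry, and the secondary alkyl bromide does not undergo oxidative addition at room temperature.

Step 20
Reactants: 28 tert-butyl{[(1R,3E)-1-[(2S,4Z,7S,8R)-7-bromo-8-ethyl-3,6,7,8-tetrahydro-2H-oxocin-2-yl]-6-(trimethylsilyl)hex-3-en-5-yn-1-yl]oxy}dimethylsilane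
Product: 29 (1R,3E)-1-[(2S,4Z,7S,8R)-7-bromo-8-ethyl-3,6,7,8-tetrahydro-2H-oxocin-2-yl]hex-3-en-5-yn-1-ol
Conditions: Bu4NF, AcOH, THF, 0 °C → rt
Reagents that add atoms: none
Why: Fluoride desilylation removes the O-silyl and C-silyl groups together, and the acetic acid buffer suppresses E2 elimination of the C12 bromide.

Step 21
Reactants: 29 (1R,3E)-1-[(2S,4Z,7S,8R)-7-bromo-8-ethyl-3,6,7,8-tetrahydro-2H-oxocin-2-yl]hex-3-en-5-yn-1-ol
Product: 30 (1S,3R,4S,6S,7S,9R)-4,6-dibromo-3-ethyl-9-[(2E)-pent-2-en-4-yn-1-yl]-2,8-dioxabicyclo[5.2.1]decane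
Conditions: 2,4,4,6-tetrabromocyclohexa-2,5-dienone (TBCO), CH2Cl2, 0 °C, dark
Reagents that add atoms: 2,4,4,6-tetrabromocyclohexa-2,5-dienone, O=C1C(Br)=CC(Br)(Br)C=C1Br
Why: Biomimetic bromoetherification: only the bromonium ion on the face away from the C6 hydroxyl arm can be opened 5-exo at C9, so the anti addition across the Z alkene sets C9 (S) and C10 (S) and closes ring B.

**Compound list**
1 | (S)-oxiran-2-ylmethanol ((S)-glycidol) | OC[C@H]1CO1 | starting material
2 | (R)-2-{[(4-methoxybenzyl)oxy]methyl}oxirane | COc1ccc(COC[C@H]2CO2)cc1 | intermediate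
3 | lithium acetylide–ethylenediamine complex | [Li+].[C-]#C.NCCN | starting material
4 | (R)-1-[(4-methoxybenzyl)oxy]pent-4-yn-2-ol | C#CC[C@@H](O)COCc1ccc(OC)cc1 | intermediate
5 | (R)-tert-butyl({1-[(4-methoxybenzyl)oxy]pent-4-yn-2-yl}oxy)dimethylsilane | C#CC[C@@H](O[Si](C)(C)C(C)(C)C)COCc1ccc(OC)cc1 | intermediate
6 | alkenylzirconocene chloride, chlorobis(cyclopentadienyl){(1E,4R)-4-[(tert-butyldimethylsilyl)oxy]-5-[(4-methoxybenzyl)oxy]pent-1-en-1-yl}zirconium (Cp drawn sigma-bonded) | Cl[Zr](C1C=CC=C1)(C1C=CC=C1)/C=C/C[C@@H](O[Si](C)(C)C(C)(C)C)COCc1ccc(OC)cc1 | intermediate (not isolated)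
7 | tert-butyl({(2R,4E)-5-iodo-1-[(4-methoxybenzyl)oxy]pent-4-en-2-yl}oxy)dimethylsilane | I/C=C/C[C@@H](O[Si](C)(C)C(C)(C)C)COCc1ccc(OC)cc1 | intermediate
8 | (2R,4E)-2-[(tert-butyldimethylsilyl)oxy]-5-iodopent-4-en-1-ol | I/C=C/C[C@@H](O[Si](C)(C)C(C)(C)C)CO | intermediate
9 | (2R,4E)-2-[(tert-butyldimethylsilyl)oxy]-5-iodopent-4-enal | I/C=C/C[C@@H](O[Si](C)(C)C(C)(C)C)C=O | intermediate
10 | (2R,4E)-2-[(tert-butyldimethylsilyl)oxy]-5-iodopent-4-enoic acid (fragment 1) | I/C=C/C[C@@H](O[Si](C)(C)C(C)(C)C)C(=O)O | intermediate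
11 | (R)-2-aminobutanoic acid | CC[C@@H](N)C(=O)O | starting material
12 | (R)-2-diazoniobutanoate (diazonium carboxylate) | CC[C@@H]([N+]#N)C(=O)[O-] | intermediate (not isolated)
13 | (S)-3-ethyloxiran-2-one (alpha-lactone) | CC[C@@H]1OC1=O | intermediate (not isolated)
14 | (R)-2-hydroxybutanoic acid | CC[C@@H](O)C(=O)O | intermediate
15 | methyl (R)-2-hydroxybutanoate | CC[C@@H](O)C(=O)OC | intermediate
16 | methyl (R)-2-(benzyloxy)butanoate | CC[C@@H](OCc1ccccc1)C(=O)OC | intermediate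
17 | (R)-2-(benzyloxy)butanal | CC[C@@H](OCc1ccccc1)C=O | intermediate
18 | allyltrimethylsilane | C=CC[Si](C)(C)C | starting material
19 | (3R,4R)-3-(benzyloxy)hept-6-en-4-ol | CC[C@@H](OCc1ccccc1)[C@H](O)CC=C | intermediate
20 | ({[(3R,4S)-4-bromohept-6-en-3-yl]oxy}methyl)benzene | CC[C@@H](OCc1ccccc1)[C@@H](Br)CC=C | intermediate
21 | (3R,4S)-4-bromohept-6-en-3-ol (fragment 2) | CC[C@@H](O)[C@@H](Br)CC=C | intermediate
22 | (3R,4S)-4-bromohept-6-en-3-yl (2R,4E)-2-[(tert-butyldimethylsilyl)oxy]-5-iodopent-4-enoate | I/C=C/C[C@@H](O[Si](C)(C)C(C)(C)C)C(=O)O[C@H](CC)[C@@H](Br)CC=C | intermediate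
23 | aluminium hemiacetal, diisobutylaluminium alkoxide of the half-reduced ester 22 (both epimers at C7) | I/C=C/C[C@@H](O[Si](C)(C)C(C)(C)C)C(O[Al](CC(C)C)CC(C)C)O[C@H](CC)[C@@H](Br)CC=C | intermediate (not isolated)
24 | (2R,4E)-1-{[(3R,4S)-4-bromohept-6-en-3-yl]oxy}-2-[(tert-butyldimethylsilyl)oxy]-5-iodopent-4-en-1-yl acetate (both C1 epimers) | I/C=C/C[C@@H](O[Si](C)(C)C(C)(C)C)C(OC(C)=O)O[C@H](CC)[C@@H](Br)CC=C | intermediate
25 | tert-butyl{[(1E,4R,5S)-5-{[(3R,4S)-4-bromohept-6-en-3-yl]oxy}-1-iodoocta-1,7-dien-4-yl]oxy}dimethylsilane | I/C=C/C[C@@H](O[Si](C)(C)C(C)(C)C)[C@H](CC=C)O[C@H](CC)[C@@H](Br)CC=C | intermediate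
26 | tert-butyl{[(1R,3E)-1-[(2S,4Z,7S,8R)-7-bromo-8-ethyl-3,6,7,8-tetrahydro-2H-oxocin-2-yl]-4-iodobut-3-en-1-yl]oxy}dimethylsilane | I/C=C/C[C@@H](O[Si](C)(C)C(C)(C)C)[C@@H]1C/C=C\C[C@H](Br)[C@@H](CC)O1 | intermediate
27 | ethynyltrimethylsilane | C#C[Si](C)(C)C | starting material
28 | tert-butyl{[(1R,3E)-1-[(2S,4Z,7S,8R)-7-bromo-8-ethyl-3,6,7,8-tetrahydro-2H-oxocin-2-yl]-6-(trimethylsilyl)hex-3-en-5-yn-1-yl]oxy}dimethylsilane | C[Si](C)(C)C#C/C=C/C[C@@H](O[Si](C)(C)C(C)(C)C)[C@@H]1C/C=C\C[C@H](Br)[C@@H](CC)O1 | intermediate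
29 | (1R,3E)-1-[(2S,4Z,7S,8R)-7-bromo-8-ethyl-3,6,7,8-tetrahydro-2H-oxocin-2-yl]hex-3-en-5-yn-1-ol | C#C/C=C/C[C@@H](O)[C@@H]1C/C=C\C[C@H](Br)[C@@H](CC)O1 | intermediate
30 | (1S,3R,4S,6S,7S,9R)-4,6-dibromo-3-ethyl-9-[(2E)-pent-2-en-4-yn-1-yl]-2,8-dioxabicyclo[5.2.1]decane | C#C/C=C/C[C@H]1O[C@H]2C[C@@H]1O[C@H](CC)[C@@H](Br)C[C@@H]2Br | target

**Totals**
Total step count: 21.
Longest linear sequence: 14 steps (steps 1–7 then 15–21; the branch 8–14 then 15–21 is equally long).

**Three steps most likely to fail**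

Step 17 (diastereoselectivity at C7). The 1,2-induction in an acyclic oxocarbenium ion may be modest, and this is the least certain stereocentre of the route. The fallback sets out from 9 and 14 and comes back at 25; it replaces acyclic induction by a cyclic chiral acetal. Acid 14 is bis-silylated (Me3SiCl, Et3N) to trimethylsilyl (R)-2-[(trimethylsilyl)oxy]butanoate F1. F1 is condensed with aldehyde 9 (Me3SiOTf cat., CH2Cl2, −78 °C) to the cis-dioxolanone (2R,5R)-2-{(1R,3E)-1-[(tert-butyldimethylsilyl)oxy]-4-iodobut-3-en-1-yl}-5-ethyl-1,3-dioxolan-4-one F2. Allylsilane 18 with TiCl4 opens the acetal with inversion at C7 (carboxylate as leaving group) to (2R)-2-({(4S,5R,7E)-5-[(tert-butyldimethylsilyl)oxy]-8-iodoocta-1,7-dien-4-yl}oxy)butanoic acid F3, with C7 (S) and C13 (R) both in place. Me3SiCHN2 gives methyl (2R)-2-({(4S,5R,7E)-5-[(tert-butyldimethylsilyl)oxy]-8-iodoocta-1,7-dien-4-yl}oxy)butanoate F4, and iBu2AlH at −78 °C gives (2R)-2-({(4S,5R,7E)-5-[(tert-butyldimethylsilyl)oxy]-8-iodoocta-1,7-dien-4-yl}oxy)butanal F5. Chelation-controlled allylation with 18 and SnCl4 gives (3R,4R)-3-({(4S,5R,7E)-5-[(tert-butyldimethylsilyl)oxy]-8-iodoocta-1,7-dien-4-yl}oxy)hept-6-en-4-ol F6, and Appel bromination (CBr4, P(n-Oct)3) with inversion gives 25.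

Step 18 (ring-closing metathesis). The eight-membered ring closes slowly, and a ruthenium carbene formed at C9 could instead attack the iodoalkene to give a cyclohexene and a dead catalyst. The fallback sets out from 24 and comes back at 26; it redesigns the metathesis substrate so that the carbene can only start on the fragment 2 alkene. Acetate 24 is allylated with (but-3-en-2-yl)trimethylsilane and BF3·OEt2 (SE2′) to the crotyl ether tert-butyl{[(1E,4R,5S,7E)-5-{[(3R,4S)-4-bromohept-6-en-3-yl]oxy}-1-iodonona-1,7-dien-4-yl]oxy}dimethylsilane F7. With the same ruthenium catalyst, the carbene initiates at the only terminal alkene (C10) and closes onto the internal crotyl alkene with loss of propene to give 26.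

Step 21 (bromoetherification). The free enyne may compete for the bromonium source, and 6-endo or transannular oxonium pathways are possible. The fallback sets out from 26 and comes back at 30; it closes ring B before the enyne exists. Compound 26 is desilylated (Bu4NF, AcOH) to (1R,3E)-1-[(2S,4Z,7S,8R)-7-bromo-8-ethyl-3,6,7,8-tetrahydro-2H-oxocin-2-yl]-4-iodobut-3-en-1-ol F8. TBCO in CH2Cl2 cyclises F8 to (1S,3R,4S,6S,7S,9R)-4,6-dibromo-3-ethyl-9-[(2E)-3-iodoprop-2-en-1-yl]-2,8-dioxabicyclo[5.2.1]decane F9, in which the electron-poor iodoalkene does not compete. Sonogashira coupling with 27 (Pd(PPh3)4, CuI, iPr2NH) gives {(3E)-5-[(1S,3R,4S,6S,7S,9R)-4,6-dibromo-3-ethyl-2,8-dioxabicyclo[5.2.1]decan-9-yl]pent-3-en-1-yn-1-yl}trimethylsilane F10, and K2CO3 in MeOH removes the silyl group to give 30.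

**Further compounds**
F1 | step 17 | trimethylsilyl (R)-2-[(trimethylsilyl)oxy]butanoate | CC[C@@H](O[Si](C)(C)C)C(=O)O[Si](C)(C)C
F2 | step 17 | (2R,5R)-2-{(1R,3E)-1-[(tert-butyldimethylsilyl)oxy]-4-iodobut-3-en-1-yl}-5-ethyl-1,3-dioxolan-4-one | CC[C@H]1O[C@@H]([C@@H](C/C=C/I)O[Si](C)(C)C(C)(C)C)OC1=O
F3 | step 17 | (2R)-2-({(4S,5R,7E)-5-[(tert-butyldimethylsilyl)oxy]-8-iodoocta-1,7-dien-4-yl}oxy)butanoic acid | I/C=C/C[C@@H](O[Si](C)(C)C(C)(C)C)[C@H](CC=C)O[C@H](CC)C(=O)O
F4 | step 17 | methyl (2R)-2-({(4S,5R,7E)-5-[(tert-butyldimethylsilyl)oxy]-8-iodoocta-1,7-dien-4-yl}oxy)butanoate | I/C=C/C[C@@H](O[Si](C)(C)C(C)(C)C)[C@H](CC=C)O[C@H](CC)C(=O)OC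
F5 | step 17 | (2R)-2-({(4S,5R,7E)-5-[(tert-butyldimethylsilyl)oxy]-8-iodoocta-1,7-dien-4-yl}oxy)butanal | I/C=C/C[C@@H](O[Si](C)(C)C(C)(C)C)[C@H](CC=C)O[C@H](CC)C=O
F6 | step 17 | (3R,4R)-3-({(4S,5R,7E)-5-[(tert-butyldimethylsilyl)oxy]-8-iodoocta-1,7-dien-4-yl}oxy)hept-6-en-4-ol | I/C=C/C[C@@H](O[Si](C)(C)C(C)(C)C)[C@H](CC=C)O[C@H](CC)[C@H](O)CC=C
F7 | step 18 | tert-butyl{[(1E,4R,5S,7E)-5-{[(3R,4S)-4-bromohept-6-en-3-yl]oxy}-1-iodonona-1,7-dien-4-yl]oxy}dimethylsilane | I/C=C/C[C@@H](O[Si](C)(C)C(C)(C)C)[C@H](C/C=C/C)O[C@H](CC)[C@@H](Br)CC=C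
F8 | step 21 | (1R,3E)-1-[(2S,4Z,7S,8R)-7-bromo-8-ethyl-3,6,7,8-tetrahydro-2H-oxocin-2-yl]-4-iodobut-3-en-1-ol | I/C=C/C[C@@H](O)[C@@H]1C/C=C\C[C@H](Br)[C@@H](CC)O1
F9 | step 21 | (1S,3R,4S,6S,7S,9R)-4,6-dibromo-3-ethyl-9-[(2E)-3-iodoprop-2-en-1-yl]-2,8-dioxabicyclo[5.2.1]decane | I/C=C/C[C@H]1O[C@H]2C[C@@H]1O[C@H](CC)[C@@H](Br)C[C@@H]2Br
F10 | step 21 | {(3E)-5-[(1S,3R,4S,6S,7S,9R)-4,6-dibromo-3-ethyl-2,8-dioxabicyclo[5.2.1]decan-9-yl]pent-3-en-1-yn-1-yl}trimethylsilane | C[Si](C)(C)C#C/C=C/C[C@H]1O[C@H]2C[C@@H]1O[C@H](CC)[C@@H](Br)C[C@@H]2Br
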